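Amounts opened the meeting: Thursday's flask was charged with 0.10 M of starting material and 0.095 M of reagent, and its contents were wanted at 3.0 min.

| flask | starting material | reagent | remark | time |
|---|---|---|---|---|
| Thursday's | 0.10 M | 0.095 M | the very flask that is asked about, followed so far |  |
| Friday's | 0.20 M | 0.095 M | run made earlier |  |
| flask | 0.10 M | 0.0950 M |  | 3.0 min |

| run | time / s | starting material / % | single product / % |
|---|---|---|---|
| Thursday's | 10.0 | 22 | 29 |
| Thursday's | 25.0 | 19 | 26 |
| Thursday's | 50.0 | 18 | 20 |
| Friday's | 10.0 | 48 | 17 |
| Friday's | 25.0 | 45 | 11 |
| Friday's | 50.0 | 45 | 3 |
| Friday's | 80.0 | 41 | 4 |

(standard deviation of a reading: 2 percentage points)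

- a reading or a percentage of single product counts all its forms, free or not
- a reading of starting material is of its free form alone

- amount of starting material at 3.0 min, in percent of the starting material charged
- amount of single product at 3.0 min, in percent of the starting material charged
- amount of other mono adduct at 3.0 min, in percent of the starting material charged
- amount of bis adduct at 3.0 min, in percent of the starting material charged

The first chemist said that Thursday's starting material had moved from 22 % to 18 % between the first and last readings. She proposed holding it near 18 %. Over the same readings, she noted, Thursday's single product slid from 29 % to 20 %.

The second chemist wanted one number for that slide. He took the logarithm of the ratio of those two readings and divided it by the time between them, which gave 0.00929 s⁻¹. He called this the fade constant, the share of single product lost each second while starting material stands nearly still. That treats the loss as pseudo-first-order, he said, so on this reckoning the amount halves every 74.6 s.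

The first chemist replied that the constant is a reading and carries the scatter. The meeting accepted it anyway. It divided the last reading by the exponential of the fade constant times the time remaining, and this gave an estimate of 5.98 % of single product in Thursday's flask at 3.0 min. The readings show neither other mono adduct nor bis adduct, so the meeting set no figure for them.

The forecast said 16 % of starting material, 7 % of single product, 65 % of other mono adduct and 12 % of bis adduct, on the ground that “M decays after the reagent is gone”.

Thursday's flask gave 17.8 % of starting material, 3.75 % of single product, 31.2 % of other mono adduct and 24.3 % of bis adduct.

    starting material + reagent ⇌ single product (K = 410 M⁻¹, k = 4.60 M⁻¹ s⁻¹)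
    starting material + reagent → other mono adduct (k = 6.10 M⁻¹ s⁻¹)
    reagent + single product → bis adduct (k = 0.180 M⁻¹ s⁻¹)
    reagent + other mono adduct → bis adduct (k = 3.70 M⁻¹ s⁻¹)
    starting material + single product ⇌ idle adduct, settled at all times (K = 3.60 M⁻¹)
    starting material + single product → side product (k = 0.270 M⁻¹ s⁻¹)

The meeting's 5.98 % stands 2.2 percentage points above the flask's 3.75 %. The same fade constant, taken from the last reading to 2.0 min, gives an estimate of 10.4 % for this flask read then, and the flask gives 7.77 % at that time. Part of the fade is the way back to starting material and reagent, acting together with the step to other mono adduct. Against 3.75 % in the flask, the run without the way back keeps 20.6 % of single product, and the run without that step keeps 28.3 %.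

The data were computed with constants of no real substance; noise was put on by code.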